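**Plan**

1. Eudesmane locants are used throughout, also for open-chain compounds: C10 is the ring-fusion carbon with methyl C14, C5 the ring-fusion CH, C4 the carbinol carbon with methyl C15, C3 the ester carbon, C8 the ketone, C7 the vinylic carbon bearing C11.
2. Retrosynthetic cuts, in order: the C3–O acyl bond; the C11–O bond (ene oxygenation of a 7(11)-en-8-one); C7–C8 together with C5–C10, which opens both rings to an acyclic C15 trienal; last, C3–C4 (alkenylzinc plus aldehyde).
3. Enabling feature: read from C8 the skeleton is a farnesane. C8(=O)–C9=C10 is an enal whose β-carbon C10 and carbonyl C8 are 1,3-related electrophiles, and the skipped diene C4=C5–C6–C7=C11 offers C5 and C7 as 1,3-related nucleophiles, so both contacts are six-membered.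
4. Forward: geranyl acetate gives the C8–C3 aldehyde; a C8 enyne supplies C4–C7, C11–C13 and C15; one acid-triggered cascade closes ring A (C5–C10) and then ring B (C7–C8); oxidation, conjugation, Schenck ene reaction and angeloylation finish.
5. Stereochemistry: C3 comes from a ligand-controlled alkenylzinc addition; C4, C5 and C10 are relayed from C3 in the chair cascade (axial C3 carbonate, anti addition across the E-C4=C5 alkene, carbonate oxygen delivered to C4 cis to O3); C7 and C8 are transient.

Key step: step 7

Remark: the tert-butyl carbonate on O3 is a helper (stereocontrol, cation trap, then a temporary dioxolanone ring protecting the diol) and is removed in step 9. (−)-MIB is assumed to direct Si-face addition to aldehyde 2 as it does with other aldehydes.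

**Route**

Step 1
Reactants: 1 geranyl acetate
Product: 2 (2E)-3-methyl-6-oxohex-2-en-1-yl acetate
Conditions: O3 (about 1 equiv, Sudan red 7B end point), pyridine (cat.), CH2Cl2, −78 °C; then Me2S, −78 °C → rt
Reagents that add atoms: ozone O=[O+][O-]
Why: Chemoselective ozonolysis, in which the electron-rich distal trisubstituted alkene reacts faster than the alkene deactivated by the allylic acetate, and reductive work-up gives the aldehyde without forming a stereocentre.

Step 2
Reactants: 3 1-propynylmagnesium bromide; 4 prenyl bromide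
Product: 5 6-methylhept-5-en-2-yne
Conditions: CuBr·SMe2 (5 mol%), THF, 0 °C → rt
Reagents that add atoms: none
Why: Copper-catalysed SN2 coupling of an alkynyl Grignard reagent with a primary allylic bromide gives the skipped enyne, and no stereocentre is formed.

Step 3
Reactants: 5 6-methylhept-5-en-2-yne; 2 (2E)-3-methyl-6-oxohex-2-en-1-yl acetate
Product: 8 (2E,6R,7E)-6-hydroxy-3,7,11-trimethyldodeca-2,7,10-trien-1-yl acetate, via alkenylzirconocene chloride 6 (not isolated), via alkenyl(methyl)zinc 7 (not isolated)
Conditions: Cp2Zr(H)Cl (slight excess over 5), CH2Cl2, rt; Me2Zn, toluene, −65 °C; (−)-MIB (10 mol%), then 2, −30 → 0 °C; aq NH4Cl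
Reagents that add atoms: none
Why: Syn hydrozirconation, equilibrated by the slight excess of Cp2Zr(H)Cl, should place zirconium on the methyl-bearing alkyne carbon (this fixes the E geometry of the later C4=C5 alkene), Zr-to-Zn transmetalation gives an alkenylzinc, and its amino alcohol-catalysed asymmetric addition to the aldehyde from the Si face should set the R carbinol centre (C3) while the acetate is inert to the organozinc.

Step 4
Reactants: 8 (2E,6R,7E)-6-hydroxy-3,7,11-trimethyldodeca-2,7,10-trien-1-yl acetate
Product: 9 (2E,6R,7E)-6-[(tert-butoxycarbonyl)oxy]-3,7,11-trimethyldodeca-2,7,10-trien-1-yl acetate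
Conditions: Boc2O (1.5 equiv), DMAP (0.2 equiv), CH2Cl2, 0 °C → rt
Reagents that add atoms: di-tert-butyl dicarbonate CC(C)(C)OC(=O)OC(=O)OC(C)(C)C
Why: DMAP-catalysed acylation of the secondary allylic alcohol by Boc2O gives the tert-butyl carbonate without touching the stereocentre or the acetate.

Step 5
Reactants: 9 (2E,6R,7E)-6-[(tert-butoxycarbonyl)oxy]-3,7,11-trimethyldodeca-2,7,10-trien-1-yl acetate
Product: 10 tert-butyl (2E,6R,7E)-1-hydroxy-3,7,11-trimethyldodeca-2,7,10-trien-6-yl carbonate
Conditions: K2CO3 (0.3 equiv), MeOH, 0 °C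
Reagents that add atoms: none
Why: Base-catalysed transesterification should remove the unhindered primary acetate much faster than the hindered secondary tert-butyl carbonate reacts.

Step 6
Reactants: 10 tert-butyl (2E,6R,7E)-1-hydroxy-3,7,11-trimethyldodeca-2,7,10-trien-6-yl carbonate
Product: 11 tert-butyl (2E,6R,7E)-3,7,11-trimethyl-1-oxododeca-2,7,10-trien-6-yl carbonate
Conditions: activated MnO2 (excess), CH2Cl2, rt
Reagents that add atoms: none
Why: MnO2 oxidises the primary allylic alcohol selectively to the E-enal and leaves the isolated alkenes and the carbonate untouched.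

Step 7
Reactants: 11 tert-butyl (2E,6R,7E)-3,7,11-trimethyl-1-oxododeca-2,7,10-trien-6-yl carbonate
Product: 13 (3R,4S,5R,7R,8S,10R)-8α-hydroxyeudesm-11-ene-3α,4α-diyl carbonate, via ring A aldehyde 12 (not isolated)
Conditions: SnCl4 (0.3 equiv), CH2Cl2 (0.01 M), −78 → −30 °C; then aq NaHCO3
Reagents that add atoms: none
Why: Proposed new method: SnCl4 binds the enal of 11 so that C5 of the E-C4=C5 alkene adds to the β-carbon C10 (conjugate cation–olefin closure of six-membered ring A, exo at the enal and endo at the alkene), the neighbouring carbonate carbonyl oxygen captures the developing C4 cation in a 5-exo closure with loss of isobutene and of a proton that returns the tin enolate to the C8 aldehyde 12, and this aldehyde then closes ring B by a type 1 carbonyl-ene reaction (six-membered chair, C7–C8 bond, hydrogen passed from a C11 methyl to oxygen). The closest known reaction types are the Lewis acid-induced conjugate addition of alkenes to enals, the capture of cations by tert-butyl carbonates as in iodocarbonate cyclisation, and the citronellal-to-isopulegol carbonyl-ene cyclisation; their union in one flask is the untested part. C10 and C5 should arise in a chair with the small C14 methyl axial and the enal-bearing C9 equatorial, so that H5 and C14 end trans-diaxial as the later trans-decalin requires. C4 is set by anti addition across the alkene, the carbonate oxygen entering equatorially and cis to O3 so that C15 becomes axial, and the fixed R centre at C3 decides the absolute sense because its carbonate prefers the axial (inside) position, which avoids 1,2-allylic strain with C15 and places the oxygen within reach of C4. C7 and C8 (isopropenyl and hydroxyl both equatorial) are removed again in steps 8 and 9. The step needs 1,4- and not 1,2-attack on the enal and no hydride shift at C4: only the 1,4-mode gives a six-membered ring (1,2-attack would need an eight- or ten-membered ring), and the neighbouring carbonate should intercept C4 before a shift can occur.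

Step 8
Reactants: 13 (3R,4S,5R,7R,8S,10R)-8α-hydroxyeudesm-11-ene-3α,4α-diyl carbonate
Product: 14 (3R,4S,5R,7R,10R)-8-oxoeudesm-11-ene-3α,4α-diyl carbonate
Conditions: Dess–Martin periodinane (1.3 equiv), CH2Cl2, 0 °C → rt
Reagents that add atoms: none
Why: Dess–Martin oxidation converts the secondary alcohol to the ketone under near-neutral conditions that the carbonate and the isopropenyl group tolerate, and it removes the C8 stereocentre.

Step 9
Reactants: 14 (3R,4S,5R,7R,10R)-8-oxoeudesm-11-ene-3α,4α-diyl carbonate
Product: 15 (3R,4S,5R,10R)-3α,4α-dihydroxyeudesm-7(11)-en-8-one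
Conditions: NaOMe (0.5 equiv), MeOH, 0 °C → rt
Reagents that add atoms: none
Why: Methoxide does two jobs in one flask, base-mediated conjugation of the β,γ-unsaturated ketone to the more stable tetrasubstituted 7(11)-enone (isopulegone-to-pulegone type isomerisation, which erases C7) and methanolysis of the cyclic carbonate to the cis-diol, while C3, C4, C5 and C10 carry no acidic hydrogen and are untouched.

Step 10
Reactants: 15 (3R,4S,5R,10R)-3α,4α-dihydroxyeudesm-7(11)-en-8-one
Product: 17 (3R,4S,5R,10R)-3α,4α,11-trihydroxyeudesm-6-en-8-one, via 11-hydroperoxide 16 (not isolated)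
Conditions: O2, tetraphenylporphyrin (1 mol%), CH2Cl2, visible light, 0 °C; then PPh3 (1.1 equiv), 0 °C → rt
Reagents that add atoms: oxygen O=O
Why: The Schenck ene reaction of singlet oxygen with the s-cis enone should follow the gem rule for α,β-unsaturated carbonyls (hydrogen taken from the C6 methylene on the α-carbon, oxygen delivered to the β-carbon C11), giving the tertiary hydroperoxide with the C6=C7 enone, and PPh3 reduces the O–O bond to the alcohol; C11 is not stereogenic.

Step 11
Reactants: 17 (3R,4S,5R,10R)-3α,4α,11-trihydroxyeudesm-6-en-8-one; 18 angelic acid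
Product: 20 (3R,4S,5R,10R)-3α-angeloyloxy-4α,11-dihydroxyeudesm-6-en-8-one, via mixed anhydride 19 (not isolated)
Conditions: 18 (3 equiv), 2,4,6-trichlorobenzoyl chloride (3 equiv), Et3N (3.3 equiv), toluene, rt; then 17, toluene, 80 °C (no DMAP)
Reagents that add atoms: none
Why: Yamaguchi-type esterification through the mixed anhydride should acylate the only secondary hydroxyl (C3) while both tertiary hydroxyls stay free, and leaving out a nucleophilic catalyst should keep the Z (angelate) geometry; no stereocentre is changed.

**Compound list**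

1 | geranyl acetate, (2E)-3,7-dimethylocta-2,6-dien-1-yl acetate | CC(=O)OC/C=C(\C)CCC=C(C)C | starting material
2 | (2E)-3-methyl-6-oxohex-2-en-1-yl acetate | CC(=O)OC/C=C(\C)CCC=O | intermediate
3 | 1-propynylmagnesium bromide | CC#C[Mg]Br | starting material
4 | prenyl bromide, 1-bromo-3-methylbut-2-ene | CC(C)=CCBr | starting material
5 | 6-methylhept-5-en-2-yne | CC#CCC=C(C)C | intermediate
6 | chloro[(2E)-6-methylhepta-2,5-dien-2-yl]zirconocene | C/C(=C\CC=C(C)C)[Zr](Cl)(C1C=CC=C1)C1C=CC=C1 | intermediate
7 | methyl[(2E)-6-methylhepta-2,5-dien-2-yl]zinc | C/C(=C\CC=C(C)C)[Zn]C | intermediate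
8 | (2E,6R,7E)-6-hydroxy-3,7,11-trimethyldodeca-2,7,10-trien-1-yl acetate | CC(=O)OC/C=C(\C)CC[C@@H](O)/C(C)=C/CC=C(C)C | intermediate
9 | (2E,6R,7E)-6-[(tert-butoxycarbonyl)oxy]-3,7,11-trimethyldodeca-2,7,10-trien-1-yl acetate | CC(=O)OC/C=C(\C)CC[C@@H](OC(=O)OC(C)(C)C)/C(C)=C/CC=C(C)C | intermediate
10 | tert-butyl (2E,6R,7E)-1-hydroxy-3,7,11-trimethyldodeca-2,7,10-trien-6-yl carbonate | OC/C=C(\C)CC[C@@H](OC(=O)OC(C)(C)C)/C(C)=C/CC=C(C)C | intermediate
11 | tert-butyl (2E,6R,7E)-3,7,11-trimethyl-1-oxododeca-2,7,10-trien-6-yl carbonate | O=C/C=C(\C)CC[C@@H](OC(=O)OC(C)(C)C)/C(C)=C/CC=C(C)C | intermediate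
12 | 2-[(3aS,4R,5R,7aR)-3a,5-dimethyl-4-(3-methylbut-2-en-1-yl)-2-oxohexahydro-1,3-benzodioxol-5-yl]acetaldehyde (ring A aldehyde) | O=CC[C@@]1(C)CC[C@H]2OC(=O)O[C@@]2(C)[C@@H]1CC=C(C)C | intermediate
13 | (3R,4S,5R,7R,8S,10R)-8α-hydroxyeudesm-11-ene-3α,4α-diyl carbonate (5α-H, 7β-isopropenyl, 10β-methyl) | O=C3O[C@@H]1CC[C@]2(C)C[C@H](O)[C@@H](C(C)=C)C[C@H]2[C@]1(C)O3 | intermediate
14 | (3R,4S,5R,7R,10R)-8-oxoeudesm-11-ene-3α,4α-diyl carbonate | O=C3O[C@@H]1CC[C@]2(C)CC(=O)[C@@H](C(C)=C)C[C@H]2[C@]1(C)O3 | intermediate
15 | (3R,4S,5R,10R)-3α,4α-dihydroxyeudesm-7(11)-en-8-one | O[C@@H]1CC[C@]2(C)CC(=O)C(=C(C)C)C[C@H]2[C@]1(C)O | intermediate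
16 | (3R,4S,5R,10R)-11-hydroperoxy-3α,4α-dihydroxyeudesm-6-en-8-one | O[C@@H]1CC[C@]2(C)CC(=O)C(C(C)(C)OO)=C[C@H]2[C@]1(C)O | intermediate
17 | (3R,4S,5R,10R)-3α,4α,11-trihydroxyeudesm-6-en-8-one | O[C@@H]1CC[C@]2(C)CC(=O)C(C(C)(C)O)=C[C@H]2[C@]1(C)O | intermediate
18 | angelic acid, (2Z)-2-methylbut-2-enoic acid | C/C=C(/C)C(=O)O | starting material
19 | angelic 2,4,6-trichlorobenzoic anhydride | C/C=C(/C)C(=O)OC(=O)c1c(Cl)cc(Cl)cc1Cl | intermediate
20 | (3R,4S,5R,10R)-3α-angeloyloxy-4α,11-dihydroxyeudesm-6-en-8-one | C/C=C(/C)C(=O)O[C@@H]1CC[C@]2(C)CC(=O)C(C(C)(C)O)=C[C@H]2[C@]1(C)O | target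

**Step count and risks**

Total steps: 11. Longest linear sequence: 10 (steps 1 and 3 to 11; step 2 is the side branch).

Steps most likely to fail:

Step 7 (proposed new method). The cascade may be diverted by premature ionisation of the allylic carbonate, by collapse of the zwitterion through oxygen attack (hetero-Diels–Alder mode) or hydride shift, by closure through the other chair (cis-fused product), or by stalling after ring A.

Step 3. Incomplete regio-equilibration in the hydrozirconation and modest facial selectivity with an unbranched aliphatic aldehyde may erode isomeric and enantiomeric purity. Fallback: it sets out from alkenylzirconocene 6 and aldehyde 2 and returns at 8. Quenching 6 with I2 gives (2E)-2-iodo-6-methylhepta-2,5-diene F1, which can be freed of its regioisomer. Nozaki–Hiyama–Kishi coupling of F1 with 2 (CrCl2, NiCl2 cat., DMF) gives the racemic alcohol F2. Dess–Martin oxidation gives the enone F3. Corey–Bakshi–Shibata reduction with the (S)-oxazaborolidine and BH3·SMe2, the α-methylalkenyl group acting as the large substituent, gives (R)-8 under reagent control.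

Step 11. Z-to-E isomerisation of the angeloyl unit during activation, and slow acylation of the hindered axial C3 hydroxyl, may lower the outcome. Fallback: it sets out from 17 and returns at 20, building the Z-alkene after the ester bond exists. DCC-mediated acylation of 17 with 2-[bis(2,2,2-trifluoroethoxy)phosphoryl]propanoic acid gives the phosphonate ester F4. Still–Gennari olefination of F4 with acetaldehyde (KHMDS, 18-crown-6, THF, −78 °C) gives 20 with Z selectivity.

**Further compounds**

F1 | step 3 | (2E)-2-iodo-6-methylhepta-2,5-diene | C/C(I)=C\CC=C(C)C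
F2 | step 3 | racemic (2E,7E)-6-hydroxy-3,7,11-trimethyldodeca-2,7,10-trien-1-yl acetate | CC(=O)OC/C=C(\C)CCC(O)/C(C)=C/CC=C(C)C
F3 | step 3 | (2E,7E)-3,7,11-trimethyl-6-oxododeca-2,7,10-trien-1-yl acetate | CC(=O)OC/C=C(\C)CCC(=O)/C(C)=C/CC=C(C)C
F4 | step 11 | 3α-{2-[bis(2,2,2-trifluoroethoxy)phosphoryl]propanoyloxy}-4α,11-dihydroxyeudesm-6-en-8-one | CC(C(=O)O[C@@H]1CC[C@]2(C)CC(=O)C(C(C)(C)O)=C[C@H]2[C@]1(C)O)P(=O)(OCC(F)(F)F)OCC(F)(F)F
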